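Everything rests on breaking the C4–C5 bond of ring A (numbering: C1 CMe2, C2 CHBr, C3 CHOH, C6 spiro). C5, the methylidene-bearing carbon, lies between the ring-A methylene C4 and the spiro carbon C6. C5=CH2 is therefore read as an ethynyl group on C6, and C4 as the central carbon of a β-keto ester built on the C3 carbonyl. One gold-catalysed 6-exo-dig Conia-ene cycloisomerisation then closes ring A and installs the exocyclic alkene next to two contiguous quaternary carbons. The precursor is an acyclic tert-butyl 4-bromo-3-oxo ester. Its CMe2 carbon is bonded to the ethynyl-bearing carbon of a ketal-protected, still symmetric ring B. Only C–Br is stereogenic; C6 is set later by desymmetrisation.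

Key step: step 11

Remarks on the chemistry
- **Numbering:** target = (2S,3R,6S,8S,9R)-2-bromo-8-chloro-1,1,9-trimethyl-5-methylidenespiro[5.5]undecane-3,9-diol. C7 is the CH2 next to C8 (CHCl), C9 is C(Me)OH, and C10/C11 are the remaining ring-B CH2 groups. The S centre at C–Br in 14, 16 and 17 maps directly onto C2.
- **Assumption:** the senses of induction of (2R,5R)-2,5-diphenylpyrrolidine (step 9) and of lithium (R,R)-bis(1-phenylethyl)amide (step 14) are assigned by analogy with 3,3-dimethylbutanal and 4-tert-butylcyclohexanone. Both reagents exist in either enantiomeric form should the sense prove opposite.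
- **Ester removal:** protic acid would endanger the ketal and would conjugate the β,γ-unsaturated bromo ketone, so the tert-butyl ester is removed with TMSOTf/2,6-lutidine.
- **Catalyst:** the gold catalyst is preformed and silver-free because silver salts are halophilic.
- **C3 hydroxyl:** it receives no separate protection step. It is masked in passing as its trimethylsilyl ether in step 14 and freed in the work-up of step 16.

Step 1
Reactants: 1 1,4-dioxaspiro[4.5]decane-8-carboxylic acid; 2 3-methylbut-2-en-1-ol
Product: 3 3-methylbut-2-en-1-yl 1,4-dioxaspiro[4.5]decane-8-carboxylate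
Conditions: DCC, DMAP (cat.), CH2Cl2, 0 → 23 °C
Reagents that add atoms: none
Why: Steglich esterification couples the unhindered acid with the primary allylic alcohol under neutral conditions that spare the ketal.

Step 2
Reactants: 3 3-methylbut-2-en-1-yl 1,4-dioxaspiro[4.5]decane-8-carboxylate
Product: 6 [8-(2-methylbut-3-en-2-yl)-1,4-dioxaspiro[4.5]decan-8-yl]methanol, via silyl ketene acetal 4 (not isolated), via trimethylsilyl ester 5 (not isolated)
Conditions: LiN(i-Pr)2, THF, −78 °C; TMSCl, −78 → 65 °C; concentrate; LiAlH4, THF, 0 → 65 °C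
Reagents that add atoms: none
Why: Ireland–Claisen rearrangement: the fully substituted silyl ketene acetal has no E/Z issue, its [3,3] shift through the prenyl terminus forges the bond between the two adjacent quaternary carbons (future C6 and C1) and leaves a vinyl group, and the labile silyl ester is reduced directly by LiAlH4, which is easier than reducing the hindered carboxylate and touches neither ketal nor alkene.

Step 3
Reactants: 6 [8-(2-methylbut-3-en-2-yl)-1,4-dioxaspiro[4.5]decan-8-yl]methanol
Product: 8 3-[8-(hydroxymethyl)-1,4-dioxaspiro[4.5]decan-8-yl]-3-methylbutan-1-ol, via bis(9-BBN) adduct 7 (not isolated)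
Conditions: 9-BBN (2.5 equiv), THF, 0 → 50 °C; NaOH, H2O2, 0 → 23 °C
Reagents that add atoms: hydrogen peroxide, OO
Why: Hydroboration–oxidation: 9-BBN places boron on the terminal carbon of the neopentyl-type vinyl group for steric reasons (one equivalent is consumed by the hydroxyl group) and alkaline peroxide replaces boron by hydroxyl, all before any alkyne is present.

Step 4
Reactants: 8 3-[8-(hydroxymethyl)-1,4-dioxaspiro[4.5]decan-8-yl]-3-methylbutan-1-ol
Product: 9 [8-(4-{[tert-butyl(dimethyl)silyl]oxy}-2-methylbutan-2-yl)-1,4-dioxaspiro[4.5]decan-8-yl]methanol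
Conditions: TBSCl (1.05 equiv), imidazole, CH2Cl2, −10 → 0 °C
Reagents that add atoms: tert-butyldimethylsilyl chloride, CC(C)(C)[Si](C)(C)Cl
Why: Sterically differentiated monosilylation: the hydroxymethyl group sits on a quaternary carbon flanked by a second quaternary carbon and should react far more slowly than the open CH2CH2OH terminus.

Step 5
Reactants: 9 [8-(4-{[tert-butyl(dimethyl)silyl]oxy}-2-methylbutan-2-yl)-1,4-dioxaspiro[4.5]decan-8-yl]methanol
Product: 10 8-(4-{[tert-butyl(dimethyl)silyl]oxy}-2-methylbutan-2-yl)-1,4-dioxaspiro[4.5]decane-8-carbaldehyde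
Conditions: Dess–Martin periodinane, NaHCO3, CH2Cl2, 0 → 23 °C
Reagents that add atoms: none
Why: Dess–Martin oxidation converts the neopentyl alcohol into a non-enolisable aldehyde under buffered conditions compatible with ketal and silyl ether.

Step 6
Reactants: 10 8-(4-{[tert-butyl(dimethyl)silyl]oxy}-2-methylbutan-2-yl)-1,4-dioxaspiro[4.5]decane-8-carbaldehyde
Product: 11 tert-butyl{[3-(8-ethynyl-1,4-dioxaspiro[4.5]decan-8-yl)-3-methylbutyl]oxy}dimethylsilane
Conditions: dimethyl (1-diazo-2-oxopropyl)phosphonate, K2CO3, MeOH, 23 → 40 °C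
Reagents that add atoms: dimethyl (1-diazo-2-oxopropyl)phosphonate, COP(=O)(OC)C(=[N+]=[N-])C(C)=O
Why: Ohira–Bestmann variant of the Seyferth–Gilbert homologation: the diazophosphonate anion released by methanolysis adds to the aldehyde, and loss of phosphate and N2 followed by 1,2-hydride shift of the alkylidene carbene gives the terminal alkyne, the aldehyde being unable to enolise so that the mild base only has to overcome steric hindrance.

Step 7
Reactants: 11 tert-butyl{[3-(8-ethynyl-1,4-dioxaspiro[4.5]decan-8-yl)-3-methylbutyl]oxy}dimethylsilane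
Product: 12 3-(8-ethynyl-1,4-dioxaspiro[4.5]decan-8-yl)-3-methylbutan-1-ol
Conditions: TBAF, THF, 23 °C
Reagents that add atoms: none
Why: Fluoride-induced desilylation frees the primary alcohol without affecting the ketal or the terminal alkyne.

Step 8
Reactants: 12 3-(8-ethynyl-1,4-dioxaspiro[4.5]decan-8-yl)-3-methylbutan-1-ol
Product: 13 3-(8-ethynyl-1,4-dioxaspiro[4.5]decan-8-yl)-3-methylbutanal
Conditions: Dess–Martin periodinane, NaHCO3, CH2Cl2, 0 → 23 °C
Reagents that add atoms: none
Why: Dess–Martin oxidation stops at the aldehyde and tolerates the alkyne and the ketal.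

Step 9
Reactants: 13 3-(8-ethynyl-1,4-dioxaspiro[4.5]decan-8-yl)-3-methylbutanal
Product: 14 (2S)-2-bromo-3-(8-ethynyl-1,4-dioxaspiro[4.5]decan-8-yl)-3-methylbutanal
Conditions: (2R,5R)-2,5-diphenylpyrrolidine (20 mol%), PhCO2H (20 mol%), H2O (2 equiv), 4,4-dibromo-2,6-di-tert-butylcyclohexa-2,5-dienone (1.1 equiv), CH2Cl2–pentane 1:1, −40 °C; cold filtration through silica, used at once
Reagents that add atoms: 4,4-dibromo-2,6-di-tert-butylcyclohexa-2,5-dienone, CC(C)(C)C1=CC(Br)(Br)C=C(C(C)(C)C)C1=O
Why: Enamine-catalysed asymmetric α-bromination: the C2-symmetric amine forms the E-enamine, one face of which is shielded by a phenyl group, so the mild Br+ donor attacks the open face and sets the S centre (future C2), a reaction established for aldehydes whose α-carbon carries a tertiary alkyl group, while alkyne and ketal are inert to this reagent.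

Step 10
Reactants: 14 (2S)-2-bromo-3-(8-ethynyl-1,4-dioxaspiro[4.5]decan-8-yl)-3-methylbutanal; 15 tert-butyl diazoacetate
Product: 16 tert-butyl (4S)-4-bromo-5-(8-ethynyl-1,4-dioxaspiro[4.5]decan-8-yl)-5-methyl-3-oxohexanoate
Conditions: SnCl2 (15 mol%), CH2Cl2, 0 → 23 °C
Reagents that add atoms: none
Why: Roskamp homologation: the diazo carbon adds to the SnCl2-activated aldehyde and a 1,2-hydride shift with loss of N2 gives the β-keto ester, the base-free medium and the bulky tertiary-alkyl neighbour keeping the C–Br centre from enolising and from any displacement by the ester oxygen.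

Step 11
Reactants: 16 tert-butyl (4S)-4-bromo-5-(8-ethynyl-1,4-dioxaspiro[4.5]decan-8-yl)-5-methyl-3-oxohexanoate
Product: 17 tert-butyl (2S)-2-bromo-9,9-(ethylenedioxy)-3-hydroxy-1,1-dimethyl-5-methylidenespiro[5.5]undec-3-ene-4-carboxylate
Conditions: Ph3PAuNTf2 (5 mol%), 4 Å MS, CH2Cl2, 23 → 40 °C
Reagents that add atoms: none
Why: The cationic monovalent gold centre binds the ethynyl group on the quaternary carbon, the hydrogen-bonded enol of the β-keto ester attacks the internal alkyne carbon (future C5) through its central carbon (future C4) anti to the metal, and protodeauration of the vinylgold species releases the 1,1-disubstituted alkene and the catalyst. This is a Conia-ene cycloisomerisation of an ω-alkynyl β-keto ester, a known reaction class that includes six-membered closures. Ring A closes in the 6-exo-dig mode, helped by the Thorpe–Ingold effect of the two contiguous quaternary carbons, whereas the 7-endo alternative would require attack at the terminal alkyne carbon, which bears less positive charge. No stereocentre is created, because ring B is still symmetric and C4 ends as an enol carbon, so only the C–Br centre has to be carried through. The direction of enolisation is secured by the ester, which makes the CH2 between the two carbonyl groups far more acidic than the CHBr hydrogen, and the neutral, base-free and silver-free medium offers no path for epimerisation, bromide abstraction, loss of ketal or tert-butyl group, or drift of the new alkene into conjugation. The selectivity most needed is attack through carbon and not through the ketone oxygen, which is favoured because the enol oxygen is tied up in the hydrogen bond to the ester carbonyl.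

Step 12
Reactants: 17 tert-butyl (2S)-2-bromo-9,9-(ethylenedioxy)-3-hydroxy-1,1-dimethyl-5-methylidenespiro[5.5]undec-3-ene-4-carboxylate
Product: 21 (2S)-2-bromo-9,9-(ethylenedioxy)-1,1-dimethyl-5-methylidenespiro[5.5]undecan-3-one, via bis-silyl derivative 18 (not isolated), via β-keto acid 19 (not isolated), via dienol 20 (not isolated)
Conditions: TMSOTf (3 equiv), 2,6-lutidine (4 equiv), CH2Cl2, 0 °C; pH 7 phosphate buffer–THF, 23 → 45 °C; used without chromatography
Reagents that add atoms: none
Why: Silyl-triflate-mediated tert-butyl ester cleavage buffered by lutidine (conditions under which ketone ketals persist) gives the bis-silyl derivative, neutral hydrolysis frees the β-keto acid, which loses CO2 through the cyclic six-centre transition state, and the dienol is protonated kinetically at C4, so that no acid or base able to conjugate the alkene or epimerise C2 is present.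

Step 13
Reactants: 21 (2S)-2-bromo-9,9-(ethylenedioxy)-1,1-dimethyl-5-methylidenespiro[5.5]undecan-3-one
Product: 23 (2S,3R)-2-bromo-3-hydroxy-1,1-dimethyl-5-methylidenespiro[5.5]undecan-9-one, via ketal bromohydrin 22 (not isolated)
Conditions: i-Bu2AlH (1.5 equiv), CH2Cl2, −78 °C; 1 M HCl–THF, 0 → 23 °C
Reagents that add atoms: water, O
Why: Hydride reduction under steric approach control followed by acid ketal hydrolysis: ring A takes the chair with bromine equatorial (an axial bromine would clash with the axial ring-B CH2 on C6), the axial C1 methyl blocks the axial trajectory at C3, so hydride arrives equatorially and gives the axial 3R alcohol cis to bromine, a relationship that cannot close to an epoxide, and the acidic work-up then unmasks the C9 ketone.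

Step 14
Reactants: 23 (2S,3R)-2-bromo-3-hydroxy-1,1-dimethyl-5-methylidenespiro[5.5]undecan-9-one
Product: 24 (2S,3R,6S)-2-bromo-1,1-dimethyl-5-methylidene-3,9-bis(trimethylsilyloxy)spiro[5.5]undec-8-ene
Conditions: (R,R)-bis(1-phenylethyl)amine hydrochloride (2.6 equiv), n-BuLi (5.2 equiv), THF, −78 → 0 °C; TMSCl (6 equiv), −100 °C; add 23, −100 → 0 °C; Et3N, aq. NaHCO3; used crude
Reagents that add atoms: trimethylsilyl chloride, C[Si](C)(C)Cl
Why: Enantiotopic-group-selective deprotonation by a chiral lithium amide with internal silyl quench, an established desymmetrisation of 4,4-disubstituted cyclohexanones: ring B is locked with C1 equatorial and C5 axial, the base removes the axial hydrogen of the α-CH2 that becomes C8 and thereby fixes C6 as S, the C3 alkoxide is silylated in the same flask, and the equatorial C2 bromide has no antiperiplanar hydrogen for elimination.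

Step 15
Reactants: 24 (2S,3R,6S)-2-bromo-1,1-dimethyl-5-methylidene-3,9-bis(trimethylsilyloxy)spiro[5.5]undec-8-ene
Product: 25 (2S,3R,6S,8S)-2-bromo-8-chloro-1,1-dimethyl-5-methylidene-3-(trimethylsilyloxy)spiro[5.5]undecan-9-one
Conditions: NCS (1.05 equiv), CH2Cl2, 0 → 23 °C
Reagents that add atoms: N-chlorosuccinimide, O=C1CCC(=O)N1Cl
Why: Regiospecific electrophilic chlorination of a silyl enol ether: NCS approaches C8 from the face away from the pseudo-axial C5, placing chlorine cis to C1, and this equatorial 8S chloride is also the thermodynamic epimer because an axial chlorine would be syn-axial to C5, so any kinetic leakage converges on it.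

Step 16
Reactants: 25 (2S,3R,6S,8S)-2-bromo-8-chloro-1,1-dimethyl-5-methylidene-3-(trimethylsilyloxy)spiro[5.5]undecan-9-one
Product: 27 (2S,3R,6S,8S,9R)-2-bromo-8-chloro-1,1,9-trimethyl-5-methylidenespiro[5.5]undecane-3,9-diol, via trimethylsilyl ether 26 (not isolated)
Conditions: MeLi, ClTi(OiPr)3, Et2O, −40 → 0 °C; add 25, −30 → 23 °C; 1 M HCl–THF, 23 °C
Reagents that add atoms: methyllithium, [Li]C, transmetallated in the flask to methyltitanium triisopropoxide, C[Ti](OC(C)C)(OC(C)C)OC(C)C
Why: Carbonyl addition of a non-basic organotitanium reagent: MeTi(OiPr)3 neither enolises the α-chloro ketone nor displaces halide, it attacks the locked chair from the equatorial side, anti to the C8 chlorine, giving equatorial methyl and axial 9R hydroxyl cis to chlorine (no epoxide closure possible), and the acidic work-up cleaves the labile trimethylsilyl ether.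

Compound list
1 | 1,4-dioxaspiro[4.5]decane-8-carboxylic acid | OC(=O)C1CCC2(CC1)OCCO2 | starting material
2 | 3-methylbut-2-en-1-ol (prenol) | CC(C)=CCO | starting material
3 | 3-methylbut-2-en-1-yl 1,4-dioxaspiro[4.5]decane-8-carboxylate | CC(C)=CCOC(=O)C1CCC2(CC1)OCCO2 | intermediate
4 | silyl ketene acetal, 8-{[(3-methylbut-2-en-1-yl)oxy](trimethylsilyloxy)methylidene}-1,4-dioxaspiro[4.5]decane | CC(C)=CCOC(O[Si](C)(C)C)=C1CCC2(CC1)OCCO2 | intermediate
5 | trimethylsilyl 8-(2-methylbut-3-en-2-yl)-1,4-dioxaspiro[4.5]decane-8-carboxylate | C=CC(C)(C)C1(C(=O)O[Si](C)(C)C)CCC2(CC1)OCCO2 | intermediate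
6 | [8-(2-methylbut-3-en-2-yl)-1,4-dioxaspiro[4.5]decan-8-yl]methanol | C=CC(C)(C)C1(CO)CCC2(CC1)OCCO2 | intermediate
7 | bis(9-BBN) adduct of 6 (B-alkyl at the chain terminus, B-alkoxy at the hydroxymethyl oxygen) | O(CC1(CCC2(CC1)OCCO2)C(C)(C)CCB1C2CCCC1CCC2)B1C2CCCC1CCC2 | intermediate
8 | 3-[8-(hydroxymethyl)-1,4-dioxaspiro[4.5]decan-8-yl]-3-methylbutan-1-ol | OCCC(C)(C)C1(CO)CCC2(CC1)OCCO2 | intermediate
9 | [8-(4-{[tert-butyl(dimethyl)silyl]oxy}-2-methylbutan-2-yl)-1,4-dioxaspiro[4.5]decan-8-yl]methanol | CC(C)(C)[Si](C)(C)OCCC(C)(C)C1(CO)CCC2(CC1)OCCO2 | intermediate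
10 | 8-(4-{[tert-butyl(dimethyl)silyl]oxy}-2-methylbutan-2-yl)-1,4-dioxaspiro[4.5]decane-8-carbaldehyde | CC(C)(C)[Si](C)(C)OCCC(C)(C)C1(C=O)CCC2(CC1)OCCO2 | intermediate
11 | tert-butyl{[3-(8-ethynyl-1,4-dioxaspiro[4.5]decan-8-yl)-3-methylbutyl]oxy}dimethylsilane | CC(C)(C)[Si](C)(C)OCCC(C)(C)C1(C#C)CCC2(CC1)OCCO2 | intermediate
12 | 3-(8-ethynyl-1,4-dioxaspiro[4.5]decan-8-yl)-3-methylbutan-1-ol | OCCC(C)(C)C1(C#C)CCC2(CC1)OCCO2 | intermediate
13 | 3-(8-ethynyl-1,4-dioxaspiro[4.5]decan-8-yl)-3-methylbutanal | O=CCC(C)(C)C1(C#C)CCC2(CC1)OCCO2 | intermediate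
14 | (2S)-2-bromo-3-(8-ethynyl-1,4-dioxaspiro[4.5]decan-8-yl)-3-methylbutanal | O=C[C@@H](Br)C(C)(C)C1(C#C)CCC2(CC1)OCCO2 | intermediate
15 | tert-butyl diazoacetate | CC(C)(C)OC(=O)C=[N+]=[N-] | starting material
16 | tert-butyl (4S)-4-bromo-5-(8-ethynyl-1,4-dioxaspiro[4.5]decan-8-yl)-5-methyl-3-oxohexanoate (key-step precursor) | CC(C)(C)OC(=O)CC(=O)[C@@H](Br)C(C)(C)C1(C#C)CCC2(CC1)OCCO2 | intermediate
17 | tert-butyl (2S)-2-bromo-9,9-(ethylenedioxy)-3-hydroxy-1,1-dimethyl-5-methylidenespiro[5.5]undec-3-ene-4-carboxylate (key-step product, enol form) | C=C1C(C(=O)OC(C)(C)C)=C(O)[C@@H](Br)C(C)(C)C12CCC3(CC2)OCCO3 | intermediate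
18 | trimethylsilyl (2S)-2-bromo-9,9-(ethylenedioxy)-1,1-dimethyl-5-methylidene-3-(trimethylsilyloxy)spiro[5.5]undec-3-ene-4-carboxylate | C=C1C(C(=O)O[Si](C)(C)C)=C(O[Si](C)(C)C)[C@@H](Br)C(C)(C)C12CCC3(CC2)OCCO3 | intermediate
19 | (2S)-2-bromo-9,9-(ethylenedioxy)-3-hydroxy-1,1-dimethyl-5-methylidenespiro[5.5]undec-3-ene-4-carboxylic acid | C=C1C(C(=O)O)=C(O)[C@@H](Br)C(C)(C)C12CCC3(CC2)OCCO3 | intermediate
20 | (2S)-2-bromo-9,9-(ethylenedioxy)-1,1-dimethyl-5-methylidenespiro[5.5]undec-3-en-3-ol (dienol) | C=C1C=C(O)[C@@H](Br)C(C)(C)C12CCC3(CC2)OCCO3 | intermediate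
21 | (2S)-2-bromo-9,9-(ethylenedioxy)-1,1-dimethyl-5-methylidenespiro[5.5]undecan-3-one | C=C1CC(=O)[C@@H](Br)C(C)(C)C12CCC3(CC2)OCCO3 | intermediate
22 | (2S,3R)-2-bromo-9,9-(ethylenedioxy)-1,1-dimethyl-5-methylidenespiro[5.5]undecan-3-ol | C=C1C[C@@H](O)[C@@H](Br)C(C)(C)C12CCC3(CC2)OCCO3 | intermediate
23 | (2S,3R)-2-bromo-3-hydroxy-1,1-dimethyl-5-methylidenespiro[5.5]undecan-9-one | C=C1C[C@@H](O)[C@@H](Br)C(C)(C)C12CCC(=O)CC2 | intermediate
24 | (2S,3R,6S)-2-bromo-1,1-dimethyl-5-methylidene-3,9-bis(trimethylsilyloxy)spiro[5.5]undec-8-ene | C=C1C[C@@H](O[Si](C)(C)C)[C@@H](Br)C(C)(C)[C@]12CCC(O[Si](C)(C)C)=CC2 | intermediate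
25 | (2S,3R,6S,8S)-2-bromo-8-chloro-1,1-dimethyl-5-methylidene-3-(trimethylsilyloxy)spiro[5.5]undecan-9-one | C=C1C[C@@H](O[Si](C)(C)C)[C@@H](Br)C(C)(C)[C@]12CCC(=O)[C@@H](Cl)C2 | intermediate
26 | (2S,3R,6S,8S,9R)-2-bromo-8-chloro-1,1,9-trimethyl-5-methylidene-3-(trimethylsilyloxy)spiro[5.5]undecan-9-ol | C=C1C[C@@H](O[Si](C)(C)C)[C@@H](Br)C(C)(C)[C@]12CC[C@@](C)(O)[C@@H](Cl)C2 | intermediate
27 | (2S,3R,6S,8S,9R)-2-bromo-8-chloro-1,1,9-trimethyl-5-methylidenespiro[5.5]undecane-3,9-diol (CNP0121782.1) | C=C1C[C@@H](O)[C@@H](Br)C(C)(C)[C@]12CC[C@@](C)(O)[C@@H](Cl)C2 | target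

Total step count: 16. Longest linear sequence: 16 steps (from 1).

Steps most likely to fail

**1. Step 11 (key step).**
- What may go wrong: slow 6-exo closure at the congested internal alkyne carbon, competing attack through the ketone oxygen, hydration of the alkyne by adventitious water, or acid-induced migration of the new double bond into conjugation.
- Fallback (sets out from 16, returns at 17): the nucleophile is made beforehand and its oxygen is blocked. TBSOTf and Et3N in CH2Cl2 at −78 → 0 °C convert 16, by deprotonation at the doubly activated CH2, into the (Z)-tert-butyldimethylsilyl enol ether F1. This is then submitted to the known carbocyclisation of silyl enol ethers onto alkynes under cationic monovalent gold catalysis, with [(t-Bu)2(2-biphenylyl)P]Au(NCMe)SbF6 (5 mol%) in CH2Cl2–MeOH 10:1 at 23 °C. The more nucleophilic enol ether can react only through carbon. Methanol takes up the silyl group and supplies the proton for protodeauration, giving 17.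

**2. Step 9.**
- What may go wrong: slow enamine formation next to the quaternary carbon, and erosion of configuration by enolisation of the bromo aldehyde during the reaction, its isolation or step 10.
- Fallback (sets out from 13, returns at 16): the centre is set under auxiliary control on a carboxylic acid derivative.
  - Pinnick oxidation (NaClO2, NaH2PO4, 2-methylbut-2-ene, t-BuOH–H2O) gives 3-(8-ethynyl-1,4-dioxaspiro[4.5]decan-8-yl)-3-methylbutanoic acid F2.
  - Pivaloyl chloride/Et3N turns it into the mixed pivalic anhydride F3, and lithiated (S)-4-benzyl-2-oxazolidinone gives the N-acyl oxazolidinone F4.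
  - Soft enolisation (Bu2BOTf, i-Pr2NEt, CH2Cl2, −78 °C) and NBS should deliver bromine anti to the benzyl group and give the (2S)-bromo imide F5, whose minor epimer is a separable diastereomer.
  - LiOH/H2O2 releases the (2S)-bromo acid F6.
  - Masamune–Brooks homologation through the acyl imidazolide F7 (carbonyldiimidazole, then Mg(O2CCH2CO2t-Bu)2, THF, 23 °C) gives 16 under near-neutral conditions.

**3. Step 12.**
- What may go wrong: opening of the ketal by the silyl triflate, migration of the exocyclic double bond into conjugation with the ketone during or after decarboxylation, or epimerisation at C2.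
- Fallback (sets out from 14, returns at 21): the ester is changed to one that leaves under neutral transition-metal catalysis.
  - Roskamp homologation of 14 with allyl diazoacetate (SnCl2, CH2Cl2) gives the allyl β-keto ester F8.
  - Cyclisation as in step 11 gives the allyl ester of the ring-A enol F9.
  - Pd(PPh3)4 (3 mol%) and dimedone in THF at 0 → 23 °C ionise the allyl ester (Tsuji-type deallylative decarboxylation). The carboxylate loses CO2, dimedone takes up the allyl group and supplies the proton for C4, and 21 results without silyl triflate or mineral acid.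
  - Ionisation of the allyl ester by zerovalent palladium should be much faster than insertion into the hindered C–Br bond.

Further compounds
F1 | step 11 | tert-butyl (2Z,4S)-4-bromo-3-{[tert-butyl(dimethyl)silyl]oxy}-5-(8-ethynyl-1,4-dioxaspiro[4.5]decan-8-yl)-5-methylhex-2-enoate | CC(C)(C)OC(=O)/C=C(\O[Si](C)(C)C(C)(C)C)[C@@H](Br)C(C)(C)C1(C#C)CCC2(CC1)OCCO2
F2 | step 9 | 3-(8-ethynyl-1,4-dioxaspiro[4.5]decan-8-yl)-3-methylbutanoic acid | OC(=O)CC(C)(C)C1(C#C)CCC2(CC1)OCCO2
F3 | step 9 | mixed anhydride of F2 and pivalic acid | CC(C)(C)C(=O)OC(=O)CC(C)(C)C1(C#C)CCC2(CC1)OCCO2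
F4 | step 9 | (4S)-4-benzyl-3-[3-(8-ethynyl-1,4-dioxaspiro[4.5]decan-8-yl)-3-methylbutanoyl]-1,3-oxazolidin-2-one | O=C(CC(C)(C)C1(C#C)CCC2(CC1)OCCO2)N1[C@@H](Cc2ccccc2)COC1=O
F5 | step 9 | (4S)-4-benzyl-3-[(2S)-2-bromo-3-(8-ethynyl-1,4-dioxaspiro[4.5]decan-8-yl)-3-methylbutanoyl]-1,3-oxazolidin-2-one | O=C([C@@H](Br)C(C)(C)C1(C#C)CCC2(CC1)OCCO2)N1[C@@H](Cc2ccccc2)COC1=O
F6 | step 9 | (2S)-2-bromo-3-(8-ethynyl-1,4-dioxaspiro[4.5]decan-8-yl)-3-methylbutanoic acid | OC(=O)[C@@H](Br)C(C)(C)C1(C#C)CCC2(CC1)OCCO2
F7 | step 9 | (2S)-2-bromo-3-(8-ethynyl-1,4-dioxaspiro[4.5]decan-8-yl)-1-(imidazol-1-yl)-3-methylbutan-1-one | O=C([C@@H](Br)C(C)(C)C1(C#C)CCC2(CC1)OCCO2)n1ccnc1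
F8 | step 12 | prop-2-en-1-yl (4S)-4-bromo-5-(8-ethynyl-1,4-dioxaspiro[4.5]decan-8-yl)-5-methyl-3-oxohexanoate | C=CCOC(=O)CC(=O)[C@@H](Br)C(C)(C)C1(C#C)CCC2(CC1)OCCO2
F9 | step 12 | prop-2-en-1-yl (2S)-2-bromo-9,9-(ethylenedioxy)-3-hydroxy-1,1-dimethyl-5-methylidenespiro[5.5]undec-3-ene-4-carboxylate | C=C1C(C(=O)OCC=C)=C(O)[C@@H](Br)C(C)(C)C12CCC3(CC2)OCCO3
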